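# Proposed total synthesis of Epimedonin L (19)

## Analysis of the target

Epimedonin L (19) is a flavone, a 2-aryl-4H-chromen-4-one, in which ring A (C4a, C5, C6, C7, C8, C8a) is a phloroglucinol-type ring with hydroxyls on C5 and C7 and a prenyl (3-methylbut-2-en-1-yl) group on C8. Ring C is the 4-pyranone O1–C2=C3–C4(=O)–C4a=C8a, and ring B on C2 is a 4′-hydroxyphenyl ring with prenyl groups on C3′ and C5′. There is no stereocentre and no stereogenic alkene (each alkene carries two methyl groups on one carbon), so the whole problem is one of constitution. The feature on which the plan rests lies in ring C: C4 carries only oxygen, C3 only hydrogen, and O1 sits on C8a, which is flanked by C8 (prenyl) and C4a, so ring C can be cut into the ring A phenol O1–C8a/C4a, a one-carbon unit for C4, and the two alkyne carbons C3–C2 that carry ring B, without touching a prenyl-bearing carbon. The first difficulty is C8 against C6: ring A derives from threefold-symmetric phloroglucinol, and any precursor in which either ortho oxygen can close ring C also gives the 6-prenyl isomer. The second is ring B, which needs two prenyl groups ortho to one hydroxyl. The third is sensitivity: each o-prenylphenol is closed to a chroman by acid and to cyclic ethers or chromenes by I2, DDQ or peracids, and hydrogenation of the finished skeleton is excluded. Ring C must therefore be formed without acid or oxidant, and the last step must be neutral or basic.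

## Retrosynthetic reasoning

**19 to 18.** Only the three O–Si bonds at O5, O7 and O4′ are cut. Silyl ethers are chosen because a fluoride source removes them without acid, so the three o-prenylphenols are set free under conditions that cannot close chromans.

**18 to 7, 14 and 15 (key disconnection).** Ring C is cut at three bonds at once: C4a–C4, C4–C3 and O1–C2. C4 becomes carbon monoxide (15), C3–C2 become the alkyne carbons of arylacetylene 14 (ring B with both prenyl groups), and O1/C4a become the hydroxyl and the iodine-bearing carbon of iodophenol 7 (ring A with its prenyl group). The cut is made here because both arenes then arrive fully prenylated and the product is already at the flavone oxidation level, so no oxidative ring closure is needed. In 7 the iodine marks C4a and the only free hydroxyl marks O1, so the prenyl group can only end on C8. The forward reaction must insert CO at the C–I bond, join the aroyl unit to the alkyne and close the pyranone 6-endo.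

**7 to 5, 3 and 1.** Two O–Si bonds are cut first. In triol 5 the hydroxyl between C–I and C–prenyl is the only one with two ortho substituents, so a bulky silyl chloride (6) should leave exactly this hydroxyl free. The aryl–prenyl bond is cut next. In 3 the two open ring carbons are related by the mirror plane through C2 and C5, so C-alkylation with 4 can give only one constitution. The C–I bond is cut last, back to phloroglucinol (1) and iodine (2); in 1 all three ring carbons are equivalent. The C8/C6 problem is thus reduced to one steric differentiation of hydroxyls.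

**14 to 12, 10, 8 and 9.** The terminal alkyne carbon is cut (one-carbon homologation of aldehyde 12 with 13), then the O–Si bond (10 with 11). Both aryl–prenyl bonds are cut together as a double cross-coupling of stannane 9 with 8, a commercial aldehyde that already carries the two halogens ortho to the hydroxyl.

## Alternatives that were turned down

Alternative 1: The textbook route cuts C2–C3 and O1–C2. Acetophenone A1 and aldehyde 12 would give chalcone A2 by Claisen–Schmidt condensation, and the forward key step is the oxidative cyclisation of A2 (I2/DMSO or DDQ), which closes ring C.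
- The phenol that must close ring C in A2 is ortho to the future C8 prenyl group. Electrophilic iodine would engage this phenol–alkene pair in iodoetherification, and DDQ dehydrogenates o-prenylphenols to chromenes.
- The Baker–Venkataraman variant avoids the oxidant but ends in an acid-mediated cyclodehydration, and acid would close the chroman instead.
- A1 itself needs a separate regiochemical solution and acetal protecting groups, whose removal puts acid on three o-prenylphenols at the end.
- The step count is no lower than that of the chosen route.

Alternative 2: A late oxygen-to-carbon relay cuts only the C8–prenyl bond. The 5-O-prenyl ether A3 would undergo a para-Claisen–Cope rearrangement catalysed by Eu(fod)3, with a [3,3] shift from O5 to C6 followed by a [3,3] shift from C6 to C8.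
- The key step installs one of three prenyl groups and builds no ring.
- A3 presupposes the complete flavone skeleton with ring B already diprenylated, that is, the ring closure of Alternative 1 with its oxidant problem.
- It also requires alkylation of the chelated, least reactive 5-OH, so the route grows by at least three steps.
- The relay can stop after the first shift, at C6, if the second shift is slow.

Alternative 3: A late triple prenylation cuts all three aryl–prenyl bonds at once. Triiodide A4 would be coupled three times with stannane 9 under palladium catalysis.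
- A4 cannot be reached by iodinating apigenin A5 directly. In A5 ring A reacts first, at C6 and C8 when O5 is free and at C8 alone only when O5 is capped, while ring B, an aryl ring conjugated to the pyranone, would not be iodinated before C6.
- A4 would therefore have to be assembled from 8 by the chalcone route, which takes five to six steps and moves the regiochemical problem into an electrophilic iodination.
- The key step must then make the linear-versus-branched choice three times on one substrate, once at the hindered C8 between O1 and O7.
- The acetal groups needed to steer the iodination must finally be removed with acid in the presence of three o-prenylphenols.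

Key step: step 7

Assumption (remark on the chemistry): the target is achiral and its alkenes carry no E/Z information, so no stereocontrol is required. 2-Iodophloroglucinol (3) is prepared from phloroglucinol (1) rather than purchased.

## Route

Step 1
Reactants: 1 phloroglucinol (benzene-1,3,5-triol); 2 iodine
Product: 3 2-iodobenzene-1,3,5-triol
Conditions: I2 (1.0 equiv), NaHCO3 (1.1 equiv), THF–H2O (1:1), 0 °C
Reagents that add atoms: iodine 2 (II)
Why: Electrophilic aromatic iodination of a threefold-symmetric triol whose three ring carbons are equivalent, so mono-iodination can give only one product; one equivalent of I2 and the deactivating effect of the first iodine should limit further iodination.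

Step 2
Reactants: 3 2-iodobenzene-1,3,5-triol; 4 prenyl bromide (1-bromo-3-methylbut-2-ene)
Product: 5 2-iodo-4-(3-methylbut-2-en-1-yl)benzene-1,3,5-triol
Conditions: 4 (0.8 equiv), KOH (1.0 equiv), H2O, 0 °C → rt
Reagents that add atoms: 1-bromo-3-methylbut-2-ene 4 (CC(C)=CCBr)
Why: C-Alkylation of a phloroglucinol phenoxide in water, where hydrogen bonding to oxygen favours attack through carbon; the two open ring carbons of 3 are mirror-related, so only one mono-C-prenyl constitution is possible, and a deficit of 4 should hold back the second alkylation.

Step 3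
Reactants: 5 2-iodo-4-(3-methylbut-2-en-1-yl)benzene-1,3,5-triol; 6 chlorotri(propan-2-yl)silane (TIPSCl)
Product: 7 2-iodo-6-(3-methylbut-2-en-1-yl)-3,5-bis{[tri(propan-2-yl)silyl]oxy}phenol
Conditions: TIPSCl (2.1 equiv), imidazole (4 equiv), DMF, 0 °C → rt
Reagents that add atoms: chlorotri(propan-2-yl)silane 6 (CC(C)[Si](Cl)(C(C)C)C(C)C)
Why: Sterically controlled silylation: the two hydroxyls with one ortho substituent each (next to C–H) should react readily with the bulky chlorosilane, while the hydroxyl between C–I and C–prenyl is 2,6-disubstituted and should react far more slowly, so the future O1 stays free.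

Step 4
Reactants: 8 4-hydroxy-3,5-diiodobenzaldehyde; 9 tributyl(3-methylbut-2-en-1-yl)stannane
Product: 10 4-hydroxy-3,5-bis(3-methylbut-2-en-1-yl)benzaldehyde
Conditions: 9 (2.6 equiv), Pd(PPh3)4 (5 mol %), DMF, 90 °C
Reagents that add atoms: tributyl(3-methylbut-2-en-1-yl)stannane 9 (CC(C)=CC[Sn](CCCC)(CCCC)CCCC)
Why: Double Stille coupling at the two C–I bonds; the allyl unit is transferred from tin to palladium and reductive elimination at the unsubstituted allyl terminus should give the linear prenyl arene, while the aldehyde and the free phenol are tolerated under these neutral conditions.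

Step 5
Reactants: 10 4-hydroxy-3,5-bis(3-methylbut-2-en-1-yl)benzaldehyde; 11 tert-butylchlorodimethylsilane (TBSCl)
Product: 12 4-{[tert-butyl(dimethyl)silyl]oxy}-3,5-bis(3-methylbut-2-en-1-yl)benzaldehyde
Conditions: TBSCl (1.3 equiv), imidazole (2.5 equiv), DMF, 40 °C
Reagents that add atoms: tert-butylchlorodimethylsilane 11 (CC(C)(C)[Si](C)(C)Cl)
Why: Silyl ether formation on a phenol that is hindered but acidified by the para formyl group; the ether shields the phenol from the lithium reagent of step 6 and from acylation in step 7, and is removed by fluoride at the end.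

Step 6
Reactants: 12 4-{[tert-butyl(dimethyl)silyl]oxy}-3,5-bis(3-methylbut-2-en-1-yl)benzaldehyde; 13 (trimethylsilyl)diazomethane
Product: 14 tert-butyl[4-ethynyl-2,6-bis(3-methylbut-2-en-1-yl)phenoxy]dimethylsilane
Conditions: 13 (1.2 equiv), LiN(iPr)2 (1.2 equiv), THF, −78 °C → rt
Reagents that add atoms: (trimethylsilyl)diazomethane 13 (C[Si](C)(C)C=[N+]=[N-])
Why: Colvin rearrangement: lithiated 13 adds to the aldehyde, Peterson-type loss of silanolate, loss of N2 and a 1,2-hydrogen shift of the alkylidene carbene give the terminal alkyne; the aprotic low-temperature conditions spare the aryl silyl ether, which a homologation in K2CO3/MeOH would endanger.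

Step 7
Reactants: 7 2-iodo-6-(3-methylbut-2-en-1-yl)-3,5-bis{[tri(propan-2-yl)silyl]oxy}phenol; 14 tert-butyl[4-ethynyl-2,6-bis(3-methylbut-2-en-1-yl)phenoxy]dimethylsilane; 15 carbon monoxide
Product: 18 2-{4-[(tert-butyldimethylsilyl)oxy]-3,5-bis(3-methylbut-2-en-1-yl)phenyl}-8-(3-methylbut-2-en-1-yl)-5,7-bis{[tri(propan-2-yl)silyl]oxy}-4H-chromen-4-one, via ynone 16 (not isolated), via enaminone 17 (not isolated)
Conditions: PdCl2(PPh3)2 (5 mol %), CO (1 atm), Et3N (3 equiv), THF–H2O (9:1), 40 °C; then Et2NH (5 equiv), 50 °C
Reagents that add atoms: carbon monoxide 15 ([C-]#[O+])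
Why: Zerovalent palladium, formed in the flask from PdCl2(PPh3)2, inserts into the C–I bond of 7, CO inserts to give an aroyl complex of divalent palladium, the amine-deprotonated alkyne 14 is transferred to palladium, and reductive elimination gives ynone 16; this forms C4a–C4 and C4–C3, with C4 coming from CO. Et2NH then adds to the ynone to give enaminone 17, and the only free hydroxyl, on the future C8a, attacks C2 with loss of Et2NH and closes ring C through O1–C2. The closest known reaction type is the palladium-catalysed carbonylative annulation of o-iodophenols with terminal arylacetylenes to flavones (carbonylative Sonogashira coupling followed by cyclisation). Ring C closes in a net 6-endo-dig sense, run as a 6-endo-trig addition–elimination on 17, and the secondary amine is what should exclude the 5-exo-dig closure to an aurone. No stereocentre is formed. Three selectivities are needed: CO uptake before alkynylation, which copper-free conditions, the CO atmosphere and the electron-rich, doubly ortho-substituted aryl palladium species should secure; ring fusion through the right oxygen, secured because the hydroxyl between iodine and prenyl is the only free one in 7 and so places the prenyl group on C8; and reaction at the alkyne and not at the three trisubstituted alkenes, none of which is activated or placed for insertion into the aroyl–palladium bond. The medium is basic and non-oxidising, so the o-prenylphenol of 7 should not be cyclised.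

Step 8
Reactants: 18 2-{4-[(tert-butyldimethylsilyl)oxy]-3,5-bis(3-methylbut-2-en-1-yl)phenyl}-8-(3-methylbut-2-en-1-yl)-5,7-bis{[tri(propan-2-yl)silyl]oxy}-4H-chromen-4-one
Product: 19 Epimedonin L, 5,7-dihydroxy-2-[4-hydroxy-3,5-bis(3-methylbut-2-en-1-yl)phenyl]-8-(3-methylbut-2-en-1-yl)-4H-chromen-4-one
Conditions: Bu4NF (3.5 equiv), AcOH (3.5 equiv), THF, 0 °C → rt
Reagents that add atoms: none
Why: Fluoride-induced cleavage of the three aryl silyl ethers; AcOH buffers the phenoxides but is far too weak to protonate the prenyl alkenes, so the three o-prenylphenols should be released without chroman formation.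

## Compound list

1 | phloroglucinol (benzene-1,3,5-triol) | Oc1cc(O)cc(O)c1 | starting material
2 | iodine | II | starting material
3 | 2-iodobenzene-1,3,5-triol | Oc1cc(O)c(I)c(O)c1 | intermediate
4 | prenyl bromide (1-bromo-3-methylbut-2-ene) | CC(C)=CCBr | starting material
5 | 2-iodo-4-(3-methylbut-2-en-1-yl)benzene-1,3,5-triol | Oc1cc(O)c(CC=C(C)C)c(O)c1I | intermediate
6 | chlorotri(propan-2-yl)silane (TIPSCl) | CC(C)[Si](Cl)(C(C)C)C(C)C | starting material
7 | 2-iodo-6-(3-methylbut-2-en-1-yl)-3,5-bis{[tri(propan-2-yl)silyl]oxy}phenol | CC(C)=CCc1c(O)c(I)c(O[Si](C(C)C)(C(C)C)C(C)C)cc1O[Si](C(C)C)(C(C)C)C(C)C | intermediate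
8 | 4-hydroxy-3,5-diiodobenzaldehyde | O=Cc1cc(I)c(O)c(I)c1 | starting material
9 | tributyl(3-methylbut-2-en-1-yl)stannane | CC(C)=CC[Sn](CCCC)(CCCC)CCCC | starting material
10 | 4-hydroxy-3,5-bis(3-methylbut-2-en-1-yl)benzaldehyde | CC(C)=CCc1cc(C=O)cc(CC=C(C)C)c1O | intermediate
11 | tert-butylchlorodimethylsilane (TBSCl) | CC(C)(C)[Si](C)(C)Cl | starting material
12 | 4-{[tert-butyl(dimethyl)silyl]oxy}-3,5-bis(3-methylbut-2-en-1-yl)benzaldehyde | CC(C)=CCc1cc(C=O)cc(CC=C(C)C)c1O[Si](C)(C)C(C)(C)C | intermediate
13 | (trimethylsilyl)diazomethane | C[Si](C)(C)C=[N+]=[N-] | starting material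
14 | tert-butyl[4-ethynyl-2,6-bis(3-methylbut-2-en-1-yl)phenoxy]dimethylsilane | CC(C)=CCc1cc(C#C)cc(CC=C(C)C)c1O[Si](C)(C)C(C)(C)C | intermediate
15 | carbon monoxide | [C-]#[O+] | starting material
16 | 3-{4-[(tert-butyldimethylsilyl)oxy]-3,5-bis(3-methylbut-2-en-1-yl)phenyl}-1-[2-hydroxy-3-(3-methylbut-2-en-1-yl)-4,6-bis{[tri(propan-2-yl)silyl]oxy}phenyl]prop-2-yn-1-one | CC(C)=CCc1c(O)c(C(=O)C#Cc2cc(CC=C(C)C)c(O[Si](C)(C)C(C)(C)C)c(CC=C(C)C)c2)c(O[Si](C(C)C)(C(C)C)C(C)C)cc1O[Si](C(C)C)(C(C)C)C(C)C | intermediate
17 | (2E)-3-{4-[(tert-butyldimethylsilyl)oxy]-3,5-bis(3-methylbut-2-en-1-yl)phenyl}-3-(diethylamino)-1-[2-hydroxy-3-(3-methylbut-2-en-1-yl)-4,6-bis{[tri(propan-2-yl)silyl]oxy}phenyl]prop-2-en-1-one | CC(C)=CCc1c(O)c(C(=O)/C=C(\c2cc(CC=C(C)C)c(O[Si](C)(C)C(C)(C)C)c(CC=C(C)C)c2)N(CC)CC)c(O[Si](C(C)C)(C(C)C)C(C)C)cc1O[Si](C(C)C)(C(C)C)C(C)C | intermediate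
18 | 2-{4-[(tert-butyldimethylsilyl)oxy]-3,5-bis(3-methylbut-2-en-1-yl)phenyl}-8-(3-methylbut-2-en-1-yl)-5,7-bis{[tri(propan-2-yl)silyl]oxy}-4H-chromen-4-one | CC(C)=CCc1cc(-c2cc(=O)c3c(O[Si](C(C)C)(C(C)C)C(C)C)cc(O[Si](C(C)C)(C(C)C)C(C)C)c(CC=C(C)C)c3o2)cc(CC=C(C)C)c1O[Si](C)(C)C(C)(C)C | intermediate
19 | Epimedonin L, 5,7-dihydroxy-2-[4-hydroxy-3,5-bis(3-methylbut-2-en-1-yl)phenyl]-8-(3-methylbut-2-en-1-yl)-4H-chromen-4-one | CC(C)=CCc1cc(-c2cc(=O)c3c(O)cc(O)c(CC=C(C)C)c3o2)cc(CC=C(C)C)c1O | target

## Step count and least certain steps

Total step count: 8. Longest linear sequence: 5 (steps 1, 2, 3, 7, 8; the ring B branch, steps 4, 5, 6, 7, 8, is equally long).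

**Step 7 (key step).** The most likely failure is slow oxidative addition and slow CO uptake at the electron-rich, doubly ortho-substituted C–I bond. The catalyst could then be lost under CO, or the alkyne could couple directly without CO and close to a five-membered oxygen ring. A second failure mode is loss of the silyl group ortho to the ynone carbonyl before ring closure, which would let the wrong oxygen close ring C and leak the prenyl group to C6.

Fallback (no palladium, no CO; C4 comes with the ring B fragment): it sets out from 14 and 7 and comes back at 18. Alkyne 14 is lithiated with n-BuLi in THF at −78 °C and formylated with DMF to give 3-{4-[(tert-butyldimethylsilyl)oxy]-3,5-bis(3-methylbut-2-en-1-yl)phenyl}prop-2-ynal F1 after aqueous work-up. Iodophenol 7 is treated with n-BuLi (2.1 equiv) at −78 °C (deprotonation of the hydroxyl, then iodine–lithium exchange), and the aryllithium is added at once to F1 to give the racemic propargylic alcohol F2 as the coupled product. Oxidation of F2 with MnO2 in CH2Cl2 gives ynone 16, which is closed to 18 with Et2NH at 50 °C as in step 7.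

**Step 2.** The most likely failure is O-alkylation, a second C-alkylation at the remaining ring carbon, or attack at the iodine-bearing carbon with loss of iodine, because every ring position of the phenoxide is nucleophilic.

Fallback (C–C bond formed on the parent triol, iodine introduced afterwards): it sets out from 1 and 4 and comes back at 5. Phloroglucinol 1 is C-prenylated with 4 in aqueous KOH to give 2-(3-methylbut-2-en-1-yl)benzene-1,3,5-triol F3 as a triol whose two open ring carbons are again mirror-related. Iodination of F3 with I2 (1.0 equiv)/NaHCO3 in THF–H2O at 0 °C gives 5; ring iodination of the phenoxide should outrun addition of iodine to the alkene.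

**Step 3.** The most likely failure is insufficient discrimination between the hydroxyls, either by silylation of the hindered hydroxyl or by incomplete silylation of one of the others. The resulting mixture would carry the wrong free oxygen into step 7.

Fallback (regiochemistry set by an aromatic Claisen rearrangement into the only open ortho carbon, not by sterics): it sets out from 3 and comes back at 7, and it bypasses step 2 as well. Triol 3 is silylated with TIPSCl (2 equiv)/imidazole to give 2-iodo-3,5-bis{[tri(propan-2-yl)silyl]oxy}phenol F4 by reaction at the unhindered hydroxyl para to iodine and at one of the two equivalent hydroxyls ortho to it. The remaining hydroxyl of F4 is alkylated with 3-chloro-3-methylbut-1-yne (CuCl2 cat., DBU, MeCN, 0 °C) to give the 1,1-dimethylpropargyl ether {[4-iodo-5-(2-methylbut-3-yn-2-yloxy)-1,3-phenylene]bis(oxy)}bis[tri(propan-2-yl)silane] F5 as the O-alkylated product. Semi-hydrogenation of F5 over Pd/CaCO3 poisoned with Pb(OAc)2 in the presence of quinoline (H2, 1 atm, EtOAc; no prenyl alkene is present at this stage) gives the 1,1-dimethylallyl ether F6 as the substrate for the rearrangement. Heating F6 in toluene at 110 °C gives 7 by [3,3] shift to the single free ortho position, which liberates exactly the hydroxyl between iodine and prenyl.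

**Step 4.** The most likely failure is transfer of the allyl unit through its substituted terminus, incomplete second coupling, or protonolysis of the stannane by the acidic phenol.

Fallback (phenoxide C-alkylation in place of cross-coupling): it sets out from 4 and comes back at 10. Purchased 4-hydroxybenzaldehyde F7 is ortho-C-prenylated with 4 in aqueous KOH to give 4-hydroxy-3-(3-methylbut-2-en-1-yl)benzaldehyde F8 as the mono-alkylated phenol; in F7 the para position is blocked by the formyl group, so only the two ortho carbons can be alkylated. F8 is prenylated once more under the same conditions to give 10.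

## Further compounds

F1 | step 7 | 3-{4-[(tert-butyldimethylsilyl)oxy]-3,5-bis(3-methylbut-2-en-1-yl)phenyl}prop-2-ynal | CC(C)=CCc1cc(C#CC=O)cc(CC=C(C)C)c1O[Si](C)(C)C(C)(C)C
F2 | step 7 | racemic 3-{4-[(tert-butyldimethylsilyl)oxy]-3,5-bis(3-methylbut-2-en-1-yl)phenyl}-1-[2-hydroxy-3-(3-methylbut-2-en-1-yl)-4,6-bis{[tri(propan-2-yl)silyl]oxy}phenyl]prop-2-yn-1-ol | CC(C)=CCc1c(O)c(C(O)C#Cc2cc(CC=C(C)C)c(O[Si](C)(C)C(C)(C)C)c(CC=C(C)C)c2)c(O[Si](C(C)C)(C(C)C)C(C)C)cc1O[Si](C(C)C)(C(C)C)C(C)C
F3 | step 2 | 2-(3-methylbut-2-en-1-yl)benzene-1,3,5-triol | CC(C)=CCc1c(O)cc(O)cc1O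
F4 | step 3 | 2-iodo-3,5-bis{[tri(propan-2-yl)silyl]oxy}phenol | Oc1cc(O[Si](C(C)C)(C(C)C)C(C)C)cc(O[Si](C(C)C)(C(C)C)C(C)C)c1I
F5 | step 3 | {[4-iodo-5-(2-methylbut-3-yn-2-yloxy)-1,3-phenylene]bis(oxy)}bis[tri(propan-2-yl)silane] | C#CC(C)(C)Oc1cc(O[Si](C(C)C)(C(C)C)C(C)C)cc(O[Si](C(C)C)(C(C)C)C(C)C)c1I
F6 | step 3 | {[4-iodo-5-(2-methylbut-3-en-2-yloxy)-1,3-phenylene]bis(oxy)}bis[tri(propan-2-yl)silane] | C=CC(C)(C)Oc1cc(O[Si](C(C)C)(C(C)C)C(C)C)cc(O[Si](C(C)C)(C(C)C)C(C)C)c1I
F7 | step 4 | 4-hydroxybenzaldehyde (purchased) | O=Cc1ccc(O)cc1
F8 | step 4 | 4-hydroxy-3-(3-methylbut-2-en-1-yl)benzaldehyde | CC(C)=CCc1cc(C=O)ccc1O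
A1 | alternative 1 | 1-[2-hydroxy-4,6-bis(methoxymethoxy)-3-(3-methylbut-2-en-1-yl)phenyl]ethan-1-one | CC(=O)c1c(O)c(CC=C(C)C)c(OCOC)cc1OCOC
A2 | alternative 1 | (2E)-3-{4-[(tert-butyldimethylsilyl)oxy]-3,5-bis(3-methylbut-2-en-1-yl)phenyl}-1-[2-hydroxy-4,6-bis(methoxymethoxy)-3-(3-methylbut-2-en-1-yl)phenyl]prop-2-en-1-one | CC(C)=CCc1cc(/C=C/C(=O)c2c(O)c(CC=C(C)C)c(OCOC)cc2OCOC)cc(CC=C(C)C)c1O[Si](C)(C)C(C)(C)C
A3 | alternative 2 | 7-(methoxymethoxy)-2-[4-(methoxymethoxy)-3,5-bis(3-methylbut-2-en-1-yl)phenyl]-5-[(3-methylbut-2-en-1-yl)oxy]-4H-chromen-4-one | CC(C)=CCOc1cc(OCOC)cc2oc(-c3cc(CC=C(C)C)c(OCOC)c(CC=C(C)C)c3)cc(=O)c12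
A4 | alternative 3 | 2-[3,5-diiodo-4-(methoxymethoxy)phenyl]-8-iodo-5,7-bis(methoxymethoxy)-4H-chromen-4-one | COCOc1cc(OCOC)c2c(=O)cc(-c3cc(I)c(OCOC)c(I)c3)oc2c1I
A5 | alternative 3 | apigenin, 5,7-dihydroxy-2-(4-hydroxyphenyl)-4H-chromen-4-one | O=c1cc(-c2ccc(O)cc2)oc2cc(O)cc(O)c12
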